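**Retrosynthetic overview** (terpenoid carbons in caryophyllane numbering: C1/C9 = cyclobutane ring-fusion carbons, C4 = O-bearing quaternary carbon, C5 = its CH neighbour, C8 = methylidene carbon)
1. Target ⇐ the C8 ketone, by C9 epimerisation to the trans-fused cyclobutane and Wittig methylenation.
2. Key disconnection: the C7–C8 bond of the nine-membered ring, with the C4–O bond of the dihydropyran made in the same operation ⇐ radical ring expansion of a 3-alkyl-3-methylbicyclo[4.2.0]octan-2-one. A C7 radical adds to the C8 carbonyl, the alkoxyl radical cleaves C4–C8, and the tertiary C4 radical is oxidised and trapped by the trione enol oxygen.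
3. That precursor ⇐ a γ-iodo aldehyde plus the acylfilicinic acid (reductive Knoevenagel alkylation); the C5 stereocentre ⇐ iridium-catalysed branched allylation of a tetrasubstituted enol silane with 4-vinyl-1,3-dioxolan-2-one.
4. Enol silane ⇐ cyclohex-2-en-1-one + 2-methylpropene (enantioselective [2+2] photocycloaddition sets C1), then α-methylenation and 1,4-hydrosilylation; acyl trione ⇐ methyl isobutyrate + diketene + (S)-2-methylbutanoic acid.
5. Ring order: cyclobutane (on the six-membered carbocycle) → trione ring (separate branch) → nine-membered carbocycle and dihydropyran together in the key step.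

Assumption: the quaternary carbon that becomes C4 (C3 in bicyclo numbering) is carried as an epimer mixture and left undefined in the SMILES until the key step, because that step erases it; the same holds for the transient Mannich-base centre.

**Step 1**
Reactants: 1 methyl 2-methylpropanoate (methyl isobutyrate); 2 diketene (4-methylideneoxetan-2-one)
Product: 5 filicinic acid (3,5-dihydroxy-4,4-dimethylcyclohexa-2,5-dien-1-one), via lithium enolate of methyl isobutyrate 3 (not isolated), via methyl 2,2-dimethyl-3,5-dioxohexanoate lithium enolate 4 (not isolated)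
Conditions: LiN(iPr)2 (LDA, 1.05 equiv), THF, −78 °C; 2, −78 °C; then LDA (2 equiv), −78 → 25 °C; aq. HCl
Reagents that add atoms: none
Why: Proposed new method: the hindered ester enolate should open the β-lactone of diketene at the acyl carbon (C-acetoacetylation, as diketene does with other hard nucleophiles), and the derived diketone dianion then closes the six-membered ring by intramolecular Claisen (Dieckmann-type) condensation onto the methyl ester, the closest known chemistry being Harris-type cyclisations of 3,5-dioxoalkanoate polyanions; no stereocentre is formed.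

**Step 2**
Reactants: 5 filicinic acid; 6 (2S)-2-methylbutanoic acid
Product: 8 3,5-dihydroxy-6,6-dimethyl-2-[(2S)-2-methylbutanoyl]cyclohexa-2,4-dien-1-one, via enol ester 7 (not isolated)
Conditions: DCC, DMAP (1.2 equiv), CH2Cl2, 0 → 25 °C
Reagents that add atoms: none
Why: Steglich O-acylation followed by DMAP-mediated O→C acyl migration is the standard entry to 2-acyl-1,3-diones; the two nucleophilic ring carbons of 5 are equivalent, and the mild conditions leave the (S) centre of the acid untouched.

**Step 3**
Reactants: 9 cyclohex-2-en-1-one; 10 2-methylpropene (isobutene)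
Product: 12 (1R,6R)-7,7-dimethylbicyclo[4.2.0]octan-2-one (cis-fused), via trans-fused photoadduct 11 (not isolated)
Conditions: 10 (excess), chiral prolinol-derived B-aryl-1,3,2-oxazaborolidine activated by AlBr3 (50 mol%), hν (366 nm), CH2Cl2, −75 °C; then basic Al2O3, CH2Cl2, 25 °C
Reagents that add atoms: none
Why: Bach's Lewis-acid-catalysed enantioselective intermolecular enone–alkene [2+2] photocycloaddition gives the head-to-tail adduct; the catalyst antipode is chosen to set the β-carbon (C6, the future C1) as R, and alumina epimerises the α-carbon so that only the cis-fused ketone remains.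

**Step 4**
Reactants: 12 (1R,6R)-7,7-dimethylbicyclo[4.2.0]octan-2-one
Product: 16 (1R,6R)-7,7-dimethyl-3-methylidenebicyclo[4.2.0]octan-2-one, via lithium enolate 13 (not isolated), via Mannich base 14 (not isolated), via ammonium iodide 15 (not isolated)
Conditions: LDA, THF, −78 °C; CH2=NMe2+ I−, −78 → 0 °C; then MeI, 25 °C; then DBU, CH2Cl2, 25 °C
Reagents that add atoms: N,N-dimethylmethylideneammonium iodide (Eschenmoser's salt), C=[N+](C)C.[I-]
Why: Kinetic deprotonation occurs at the unhindered C3 methylene and not at the ring-fusion methine, and Mannich reaction, N-methylation and Hofmann-type elimination (Eschenmoser methylenation) give the exocyclic enone; no stereocentre is created or disturbed.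

**Step 5**
Reactants: 16 (1R,6R)-7,7-dimethyl-3-methylidenebicyclo[4.2.0]octan-2-one
Product: 17 triethyl{[(1R,6R)-3,7,7-trimethylbicyclo[4.2.0]oct-2-en-2-yl]oxy}silane
Conditions: Et3SiH, RhCl(PPh3)3 (1 mol%), THF, 50 °C
Reagents that add atoms: triethylsilane, CC[SiH](CC)CC
Why: Rhodium-catalysed 1,4-hydrosilylation of the enone (Ojima) delivers the tetrasubstituted enol silane regiospecifically and installs the future C4 methyl group, which direct enolisation of a 3-methyl ketone could not guarantee; no stereocentre is formed.

**Step 6**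
Reactants: 17 triethylsilyl enol ether; 18 4-vinyl-1,3-dioxolan-2-one (racemic, 2.5 equiv)
Product: 19 (1R,6R)-3-[(2R)-1-hydroxybut-3-en-2-yl]-3,7,7-trimethylbicyclo[4.2.0]octan-2-one (C3 epimers)
Conditions: [Ir(cod)Cl]2 (2 mol%), Feringa-type phosphoramidite ligand (4 mol%, antipode giving the 2R side-chain centre), CsF (1.1 equiv), ZnF2 (0.2 equiv), THF, 25 → 40 °C; aq. NH4Cl
Reagents that add atoms: none
Why: Proposed new method: decarboxylative ionisation of 18 gives an iridium π-allyl complex that the fluoride-released tetrasubstituted enolate attacks at the substituted terminus, so the ligand alone fixes the allylic stereocentre (the future C5) while the quaternary-carbon configuration is irrelevant; the closest known reactions are Hartwig's iridium-catalysed branched allylation of enol silanes and Stoltz's iridium-catalysed formation of vicinal quaternary/tertiary centres.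

**Step 7**
Reactants: 19 homoallylic alcohol
Product: 21 (1R,6R)-3-[(2R)-1-hydroxy-4-iodobutan-2-yl]-3,7,7-trimethylbicyclo[4.2.0]octan-2-one (C3 epimers), via bis(9-borabicyclononyl) adduct 20 (not isolated)
Conditions: 9-BBN (2.3 equiv), THF, 0 → 25 °C; then NaOMe, MeOH, I2, 0 °C
Reagents that add atoms: iodine, II
Why: Anti-Markovnikov hydroboration of the terminal vinyl group is much faster than reduction of the hindered α-quaternary ketone, and base-induced iodinolysis of the primary C–B bond (Brown/Kabalka) gives the primary iodide; no stereocentre is touched.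

**Step 8**
Reactants: 21 iodo alcohol
Product: 22 (2R)-4-iodo-2-[(1R,6R)-3,7,7-trimethyl-2-oxobicyclo[4.2.0]octan-3-yl]butanal (C3 epimers)
Conditions: Dess–Martin periodinane, CH2Cl2, 0 → 25 °C
Reagents that add atoms: none
Why: Dess–Martin oxidation of the primary alcohol is neutral and tolerates the alkyl iodide, and the α-stereocentre next to the quaternary carbon is too hindered to enolise under these conditions.

**Step 9**
Reactants: 22 iodo aldehyde; 8 acylfilicinic acid
Product: 24 3,5-dihydroxy-4-{(2R)-4-iodo-2-[(1R,6R)-3,7,7-trimethyl-2-oxobicyclo[4.2.0]octan-3-yl]butyl}-6,6-dimethyl-2-[(2S)-2-methylbutanoyl]cyclohexa-2,4-dien-1-one (C3 epimers), via alkylidene trione 23 (not isolated)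
Conditions: Hantzsch ester (1.2 equiv), L-proline (20 mol%), CH2Cl2, 25 °C, dark
Reagents that add atoms: none
Why: Three-component reductive alkylation (Knoevenagel condensation at the only free ring carbon of 8, then conjugate hydride transfer from the Hantzsch ester; Ramachary) installs the CH2 link without base, so the primary iodide and the aldehyde-derived stereocentre survive.

**Step 10 (key step)**
Reactants: 24 iodo ketone carrying the acyl trione
Product: 25 ring-expanded keto chroman, i.e. the target skeleton with C8=O in place of C8=CH2 and a cis C1/C9 ring fusion, (1R,4R,5S,9R), acyl (2S)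
Conditions: fac-Ir(ppy)3 (2 mol%; ppy = 2-phenylpyridinato), 2,6-lutidine (1.5 equiv), MeCN (0.01 M), blue LEDs (450 nm), 25 °C
Reagents that add atoms: none
Why: Proposed new method: the excited photocatalyst reduces the C–I bond and the primary C7 radical adds 5-exo to the C8 carbonyl (forming C7–C8). The resulting alkoxyl radical cleaves the C4–C8 bond to open the nine-membered ring and release the tertiary C4 radical. This radical, the only one in the equilibrating set that the tetravalent iridium species can oxidise, becomes a cation that the free enol oxygen next to the gem-dimethyl carbon captures through a chair-like six-membered transition state. Both nine-ring bonds (C3, C6) are expected to sit equatorial there with the C4 methyl anti to H5, which would set C4 as R relative to the existing C5 centre. The closest known reactions are the Dowd–Beckwith three-carbon ring expansion and photoredox radical–polar crossover etherification of tertiary radicals.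

**Step 11**
Reactants: 25 cis-fused keto chroman
Product: 27 CNP0591516.2 (target), (1R,4R,5S,9S), acyl (2S), via trans-fused ketone potassium salt 26 (not isolated)
Conditions: KOtBu (2 equiv), t-BuOH–THF, 25 °C; then Ph3PCH3Br/KOtBu (5 equiv each), THF, 0 → 50 °C; aq. NH4Cl
Reagents that add atoms: methyltriphenylphosphonium bromide, C[P+](c1ccccc1)(c1ccccc1)c1ccccc1.[Br-]
Why: Base equilibrates C9 (α to the C8 ketone) to the trans-fused cyclobutane, the thermodynamic isomer in the nine-membered ring as in the caryophyllene nor-ketone, and Wittig methylenation then fixes it; the acyl trione sits as its unreactive potassium enolate, which shields its carbonyls and the side-chain stereocentre.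

**Compound list**
1 | methyl 2-methylpropanoate (methyl isobutyrate) | COC(=O)C(C)C | starting material
2 | diketene (4-methylideneoxetan-2-one) | C=C1CC(=O)O1 | starting material
3 | lithium 1-methoxy-2-methylprop-1-en-1-olate (not isolated) | COC(O[Li])=C(C)C | intermediate
4 | methyl 2,2-dimethyl-3,5-dioxohexanoate, formed as its lithium enolate (not isolated) | COC(=O)C(C)(C)C(=O)CC(C)=O | intermediate
5 | filicinic acid, 3,5-dihydroxy-4,4-dimethylcyclohexa-2,5-dien-1-one | O=C1C=C(O)C(C)(C)C(O)=C1 | intermediate
6 | (2S)-2-methylbutanoic acid | CC[C@H](C)C(=O)O | starting material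
7 | 4,4-dimethyl-3,5-dioxocyclohex-1-en-1-yl (2S)-2-methylbutanoate (not isolated) | CC[C@H](C)C(=O)OC1=CC(=O)C(C)(C)C(=O)C1 | intermediate
8 | 3,5-dihydroxy-6,6-dimethyl-2-[(2S)-2-methylbutanoyl]cyclohexa-2,4-dien-1-one | CC[C@H](C)C(=O)C1=C(O)C=C(O)C(C)(C)C1=O | intermediate
9 | cyclohex-2-en-1-one | O=C1C=CCCC1 | starting material
10 | 2-methylpropene (isobutene) | C=C(C)C | starting material
11 | (1S,6R)-7,7-dimethylbicyclo[4.2.0]octan-2-one, trans-fused (not isolated) | O=C1CCC[C@@H]2[C@@H]1CC2(C)C | intermediate
12 | (1R,6R)-7,7-dimethylbicyclo[4.2.0]octan-2-one, cis-fused | O=C1CCC[C@@H]2[C@H]1CC2(C)C | intermediate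
13 | lithium (1R,6R)-7,7-dimethylbicyclo[4.2.0]oct-2-en-2-olate (not isolated) | [Li]OC1=CCC[C@@H]2[C@H]1CC2(C)C | intermediate
14 | (1R,6R)-3-[(dimethylamino)methyl]-7,7-dimethylbicyclo[4.2.0]octan-2-one, C3 epimers (not isolated) | O=C1C(CN(C)C)CC[C@@H]2[C@H]1CC2(C)C | intermediate
15 | [(1R,6R)-7,7-dimethyl-2-oxobicyclo[4.2.0]octan-3-yl]-N,N,N-trimethylmethanaminium iodide, C3 epimers (not isolated) | O=C1C(C[N+](C)(C)C)CC[C@@H]2[C@H]1CC2(C)C.[I-] | intermediate
16 | (1R,6R)-7,7-dimethyl-3-methylidenebicyclo[4.2.0]octan-2-one | O=C1C(=C)CC[C@@H]2[C@H]1CC2(C)C | intermediate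
17 | triethyl{[(1R,6R)-3,7,7-trimethylbicyclo[4.2.0]oct-2-en-2-yl]oxy}silane | CC[Si](CC)(CC)OC1=C(C)CC[C@@H]2[C@H]1CC2(C)C | intermediate
18 | 4-vinyl-1,3-dioxolan-2-one (racemic) | C=CC1COC(=O)O1 | starting material
19 | (1R,6R)-3-[(2R)-1-hydroxybut-3-en-2-yl]-3,7,7-trimethylbicyclo[4.2.0]octan-2-one, C3 epimers | O=C1C(C)([C@H](CO)C=C)CC[C@@H]2[C@H]1CC2(C)C | intermediate
20 | (1R,6R)-3-{(2R)-4-(9-borabicyclo[3.3.1]nonan-9-yl)-1-[(9-borabicyclo[3.3.1]nonan-9-yl)oxy]butan-2-yl}-3,7,7-trimethylbicyclo[4.2.0]octan-2-one, C3 epimers (not isolated) | O=C1C(C)([C@H](COB3C4CCCC3CCC4)CCB3C4CCCC3CCC4)CC[C@@H]2[C@H]1CC2(C)C | intermediate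
21 | (1R,6R)-3-[(2R)-1-hydroxy-4-iodobutan-2-yl]-3,7,7-trimethylbicyclo[4.2.0]octan-2-one, C3 epimers | O=C1C(C)([C@H](CO)CCI)CC[C@@H]2[C@H]1CC2(C)C | intermediate
22 | (2R)-4-iodo-2-[(1R,6R)-3,7,7-trimethyl-2-oxobicyclo[4.2.0]octan-3-yl]butanal, C3 epimers | O=C1C(C)([C@H](C=O)CCI)CC[C@@H]2[C@H]1CC2(C)C | intermediate
23 | 5-hydroxy-6-{(2S)-4-iodo-2-[(1R,6R)-3,7,7-trimethyl-2-oxobicyclo[4.2.0]octan-3-yl]butylidene}-2,2-dimethyl-4-[(2S)-2-methylbutanoyl]cyclohex-4-ene-1,3-dione (not isolated) | O=C1C(C)([C@H](C=C3C(=O)C(C)(C)C(=O)C(C(=O)[C@@H](C)CC)=C3O)CCI)CC[C@@H]2[C@H]1CC2(C)C | intermediate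
24 | 3,5-dihydroxy-4-{(2R)-4-iodo-2-[(1R,6R)-3,7,7-trimethyl-2-oxobicyclo[4.2.0]octan-3-yl]butyl}-6,6-dimethyl-2-[(2S)-2-methylbutanoyl]cyclohexa-2,4-dien-1-one, C3 epimers | O=C1C(C)([C@H](CC3=C(O)C(C)(C)C(=O)C(C(=O)[C@@H](C)CC)=C3O)CCI)CC[C@@H]2[C@H]1CC2(C)C | intermediate
25 | C8-oxo, cis-cyclobutane precursor of the target, (1R,4R,5S,9R), acyl (2S) | O=C1CC[C@H]2CC3=C(O[C@]2(C)CC[C@@H]2[C@H]1CC2(C)C)C(C)(C)C(=O)C(C(=O)[C@@H](C)CC)=C3O | intermediate
26 | C8-oxo, trans-cyclobutane precursor of the target, (1R,4R,5S,9S), acyl (2S); potassium enolate in the flask (not isolated) | O=C1CC[C@H]2CC3=C(O[C@]2(C)CC[C@@H]2[C@@H]1CC2(C)C)C(C)(C)C(=O)C(C(=O)[C@@H](C)CC)=C3O | intermediate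
27 | CNP0591516.2, (1R,4R,5S,9S), acyl (2S) | C=C1CC[C@H]2CC3=C(O[C@]2(C)CC[C@@H]2[C@@H]1CC2(C)C)C(C)(C)C(=O)C(C(=O)[C@@H](C)CC)=C3O | target

**Totals and risks**
Total step count: 11. Longest linear sequence: 9 steps (steps 3–11, from cyclohex-2-en-1-one); the two-step trione branch (steps 1–2) joins at step 9.

Most likely to fail, in this order:

Step 10. The cascade asks a primary radical to attack a hindered ketone faster than it is quenched, and it relies on conformational control for the C4 configuration; the (4R) outcome is an expectation, not a precedent. Fallback, setting out from 24: separate the radical and ionic events. Irradiate 24 with Mn2(CO)10 (10 mol%, blue light, CH2Cl2, 25 °C) so that iodine-atom transfer carries the same ring expansion through to the ring-expanded tertiary iodide F1. Then ionise F1 with AgOTf and 2,6-di-tert-butylpyridine in CH2Cl2 at −40 °C, where the enol oxygen closes the dihydropyran under purely ionic, low-temperature control. This returns to 25.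

Step 6. A tetrasubstituted, sterically loaded enolate must attack the substituted terminus of the allyl–iridium complex with high enantiocontrol. Fallback, setting out from 17: organocatalytic Mukaiyama–Michael addition of 17 to commercial (E)-4-(tert-butyldimethylsilyloxy)but-2-enal under iminium catalysis (MacMillan imidazolidinone·CF3CO2H, CH2Cl2/H2O, −20 °C) sets the C5 centre under catalyst control and gives the keto aldehyde F2, with C7 already in place. NaBH(OAc)3 reduces only the aldehyde to the alcohol F3, I2/PPh3/imidazole gives the iodide F4, and HF·pyridine removes the silyl ether. This returns to 21.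

Step 1. Diketene may be deprotonated or polymerised by the ester enolate, and O-cyclisation to a pyrandione can compete. Fallback, setting out from 1: build the chain by two ordinary Claisen acylations. The enolate of 1 with acetyl chloride gives methyl 2,2-dimethyl-3-oxobutanoate F5. Its methyl-ketone enolate (LDA, 3 equiv) is then acylated with N-methoxy-N-methylacetamide to give 4, which cyclises on warming as in step 1. This returns to 5.

**Further compounds**
F1 | step 10 | ring-expanded tertiary iodide: nine-membered C8 ketone with C4(CH3)(I) (C4 epimers), cis-fused cyclobutane, (5S) side chain CH2–acyl trione | O=C1CC[C@@H](CC2=C(O)C(C)(C)C(=O)C(C(=O)[C@@H](C)CC)=C2O)C(C)(I)CC[C@@H]2[C@H]1CC2(C)C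
F2 | step 6 | 4-[(tert-butyldimethylsilyl)oxy]-3-[(1R,6R)-3,7,7-trimethyl-2-oxobicyclo[4.2.0]octan-3-yl]butanal (side-chain centre as in 21, C3 epimers) | O=C1C(C)([C@H](CO[Si](C)(C)C(C)(C)C)CC=O)CC[C@@H]2[C@H]1CC2(C)C
F3 | step 6 | (1R,6R)-3-{1-[(tert-butyldimethylsilyl)oxy]-4-hydroxybutan-2-yl}-3,7,7-trimethylbicyclo[4.2.0]octan-2-one (side-chain centre as in 21) | O=C1C(C)([C@H](CO[Si](C)(C)C(C)(C)C)CCO)CC[C@@H]2[C@H]1CC2(C)C
F4 | step 6 | (1R,6R)-3-{1-[(tert-butyldimethylsilyl)oxy]-4-iodobutan-2-yl}-3,7,7-trimethylbicyclo[4.2.0]octan-2-one (side-chain centre as in 21) | O=C1C(C)([C@H](CO[Si](C)(C)C(C)(C)C)CCI)CC[C@@H]2[C@H]1CC2(C)C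
F5 | step 1 | methyl 2,2-dimethyl-3-oxobutanoate | COC(=O)C(C)(C)C(C)=O
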